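**Plan**

- Retrosynthesis cuts, in this order: the S–O7 bond of the sulfate, the O1–C8a bond of ring C, and the C2–C3 bond. This leaves a gallacetophenone-derived ring A and a 3,4-bis(benzyloxy)benzoate ring B.
- Forward: rings A and B are joined at C2–C3 by a Claisen condensation to a 1,3-diketone. Ring C is then closed at O1–C8a by anodic oxidation, followed by 7-O-sulfation and hydrogenolysis.
- Enabling feature: ring A carries oxygens on C5, C6 and C7, and O1 sits on C8a, para to O6. C8a is therefore the free β-carbon (to the C7 carbonyl) of the 6,7-ortho-quinone. The diketone enol oxygen reaches it through a six-membered transition state, while the C5 oxygen is blocked as a benzyl ether.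
- Stereochemistry: none; the target has no stereocentre and no stereogenic double bond.

Key step: step 5

Assumption: the target is taken as the free hydrogen sulfate as drawn; the monoester is carried as its triethylammonium salt and protonated only in the last work-up.

Step 1
Reactants: 1 gallacetophenone; 2 dichlorodiphenylmethane
Product: 3 1-(4-hydroxy-2,2-diphenyl-1,3-benzodioxol-5-yl)ethanone
Conditions: Ph2CCl2 (1.2 equiv), Ph2O, 175 °C
Reagents that add atoms: dichlorodiphenylmethane, ClC(Cl)(c1ccccc1)c1ccccc1
Why: Catechol ketalisation with a gem-dichloride; the 2-OH is held in a hydrogen bond to the acetyl carbonyl, so the 3,4-diol pair should close the five-membered diphenylmethylene ketal with loss of HCl.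

Step 2
Reactants: 3 1-(4-hydroxy-2,2-diphenyl-1,3-benzodioxol-5-yl)ethanone; 4 benzyl bromide
Product: 5 1-[4-(benzyloxy)-2,2-diphenyl-1,3-benzodioxol-5-yl]ethanone
Conditions: BnBr, K2CO3, KI (cat.), DMF, 70 °C
Reagents that add atoms: benzyl bromide, BrCc1ccccc1
Why: Williamson ether synthesis on the only remaining phenol; the chelated hydroxyl needs warm DMF but the ketal and the methyl ketone are inert to carbonate.

Step 3
Reactants: 5 1-[4-(benzyloxy)-2,2-diphenyl-1,3-benzodioxol-5-yl]ethanone; 6 methyl 3,4-bis(benzyloxy)benzoate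
Product: 7 1-[4-(benzyloxy)-2,2-diphenyl-1,3-benzodioxol-5-yl]-3-[3,4-bis(benzyloxy)phenyl]propane-1,3-dione
Conditions: NaH (3 equiv), THF, reflux; then AcOH
Reagents that add atoms: methyl 3,4-bis(benzyloxy)benzoate, COC(=O)c1ccc(OCc2ccccc2)c(OCc2ccccc2)c1
Why: Crossed Claisen condensation; the sodium enolate of the methyl ketone acylates the non-enolisable benzoate, and irreversible deprotonation of the 1,3-diketone drives the equilibrium.

Step 4
Reactants: 7 1-[4-(benzyloxy)-2,2-diphenyl-1,3-benzodioxol-5-yl]-3-[3,4-bis(benzyloxy)phenyl]propane-1,3-dione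
Product: 8 1-[2-(benzyloxy)-3,4-dihydroxyphenyl]-3-[3,4-bis(benzyloxy)phenyl]propane-1,3-dione
Conditions: AcOH–H2O (4:1), 100 °C, argon
Reagents that add atoms: none
Why: Acid-catalysed ketal hydrolysis through a diaryl-stabilised oxocarbenium ion; benzyl aryl ethers withstand hot aqueous acetic acid, and the diketone cannot cyclodehydrate because its only ortho oxygen is benzylated.

Step 5
Reactants: 8 1-[2-(benzyloxy)-3,4-dihydroxyphenyl]-3-[3,4-bis(benzyloxy)phenyl]propane-1,3-dione
Product: 10 5-(benzyloxy)-2-[3,4-bis(benzyloxy)phenyl]-6,7-dihydroxy-4H-chromen-4-one, via ortho-quinone 9 (not isolated)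
Conditions: graphite anode, Pt cathode, divided cell, controlled potential at the foot of the first anodic wave (set by cyclic voltammetry of 8), charge limited to 2 F/mol, NaOAc/AcOH buffer (0.15 mol/L, pH 6)–MeCN (1:2), 2 mmol/L in 8, rt, argon; then aq. Na2S2O4
Reagents that add atoms: none
Why: Proposed new method: two-electron, two-proton anodic oxidation of the 3,4-catechol of 8 (the future O6/O7 pair, far easier to oxidise than the benzylated ring B or the diketone) should give ortho-quinone 9, whose C8a is the unsubstituted β-carbon of the C7 carbonyl; the enol oxygen of the diketone adds there in an oxa-Michael sense and loss of the C8a proton re-aromatises ring A as the 6,7-catechol 10. The closest known reaction types are the anodic oxidation of catechols in the presence of 1,3-dicarbonyl compounds, where an enol oxygen closes onto the quinone ring to give benzofurans, and the oxidative lactonisation of dihydrocaffeic acid, where a side-chain oxygen attacks the same ring position of a 4-substituted ortho-quinone to form a six-membered ring; closure of a chromone ring by a diketone enol has not been shown. Ring C closes in a 6-exo-trig mode, the attacked C8=C8a bond lying outside the new ring. No stereocentre is formed. The selectivity needed is attack at C8a and not ipso at the benzyloxy-bearing C5 or intermolecular C-alkylation by a second diketone: C8a is the only hydrogen-bearing quinone carbon within reach of the enol oxygen, C5 is donor-substituted and hindered and its adduct cannot re-aromatise without expelling benzyl oxide, and high dilution favours the intramolecular path. Over-oxidation of 10 is limited by passing only two electrons per molecule at the foot of the catechol wave, by redox exchange between any product quinone and unreacted 8, and by the reductive dithionite work-up.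

Step 6
Reactants: 10 5-(benzyloxy)-2-[3,4-bis(benzyloxy)phenyl]-6,7-dihydroxy-4H-chromen-4-one; 11 sulfur trioxide–triethylamine complex
Product: 12 triethylammonium 5-(benzyloxy)-2-[3,4-bis(benzyloxy)phenyl]-6-hydroxy-4-oxo-4H-chromen-7-yl sulfate
Conditions: SO3·NEt3 (1.1 equiv), Et3N (1.0 equiv), DMF, 0 °C to rt
Reagents that add atoms: sulfur trioxide–triethylamine complex, CC[N+](CC)(CC)S(=O)(=O)[O-]
Why: Phenol O-sulfation with a sulfur trioxide–amine complex; the 7-OH, para to the C4 carbonyl (a vinylogous acid), is the more acidic and less hindered hydroxyl, so one equivalent of reagent should sulfate its phenoxide in preference to the 6-OH flanked by the 5-benzyloxy group.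

Step 7
Reactants: 12 triethylammonium 5-(benzyloxy)-2-[3,4-bis(benzyloxy)phenyl]-6-hydroxy-4-oxo-4H-chromen-7-yl sulfate
Product: 13 6-hydroxyluteolin 7-sulfate, 2-(3,4-dihydroxyphenyl)-5,6-dihydroxy-4-oxo-4H-chromen-7-yl hydrogen sulfate
Conditions: H2 (1 atm), 10% Pd/C, MeOH–THF, rt; then sulfonic acid ion-exchange resin (H+ form), 0 °C, lyophilise
Reagents that add atoms: none
Why: Catalytic hydrogenolysis of the three benzyl aryl ethers; aryl sulfate monoester salts are inert to H2 on palladium, the chromone double bond is reduced far more slowly than benzyl C–O bonds are cleaved, and a brief cold pass through the acidic resin should give the free hydrogen sulfate.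

**Compound list**

1 | gallacetophenone, 1-(2,3,4-trihydroxyphenyl)ethanone | CC(=O)c1ccc(O)c(O)c1O | starting material
2 | dichlorodiphenylmethane | ClC(Cl)(c1ccccc1)c1ccccc1 | starting material
3 | 1-(4-hydroxy-2,2-diphenyl-1,3-benzodioxol-5-yl)ethanone | CC(=O)c1ccc2OC(c3ccccc3)(c3ccccc3)Oc2c1O | intermediate
4 | benzyl bromide | BrCc1ccccc1 | starting material
5 | 1-[4-(benzyloxy)-2,2-diphenyl-1,3-benzodioxol-5-yl]ethanone | CC(=O)c1ccc2OC(c3ccccc3)(c3ccccc3)Oc2c1OCc1ccccc1 | intermediate
6 | methyl 3,4-bis(benzyloxy)benzoate | COC(=O)c1ccc(OCc2ccccc2)c(OCc2ccccc2)c1 | starting material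
7 | 1-[4-(benzyloxy)-2,2-diphenyl-1,3-benzodioxol-5-yl]-3-[3,4-bis(benzyloxy)phenyl]propane-1,3-dione | O=C(CC(=O)c1ccc(OCc2ccccc2)c(OCc2ccccc2)c1)c1ccc2OC(c3ccccc3)(c3ccccc3)Oc2c1OCc1ccccc1 | intermediate
8 | 1-[2-(benzyloxy)-3,4-dihydroxyphenyl]-3-[3,4-bis(benzyloxy)phenyl]propane-1,3-dione | O=C(CC(=O)c1ccc(OCc2ccccc2)c(OCc2ccccc2)c1)c1ccc(O)c(O)c1OCc1ccccc1 | intermediate
9 | ortho-quinone, 1-[2-(benzyloxy)-3,4-dioxocyclohexa-1,5-dien-1-yl]-3-[3,4-bis(benzyloxy)phenyl]propane-1,3-dione | O=C(CC(=O)c1ccc(OCc2ccccc2)c(OCc2ccccc2)c1)C1=C(OCc2ccccc2)C(=O)C(=O)C=C1 | intermediate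
10 | 5-(benzyloxy)-2-[3,4-bis(benzyloxy)phenyl]-6,7-dihydroxy-4H-chromen-4-one | O=c1cc(-c2ccc(OCc3ccccc3)c(OCc3ccccc3)c2)oc2cc(O)c(O)c(OCc3ccccc3)c12 | intermediate
11 | sulfur trioxide–triethylamine complex | CC[N+](CC)(CC)S(=O)(=O)[O-] | starting material
12 | triethylammonium 5-(benzyloxy)-2-[3,4-bis(benzyloxy)phenyl]-6-hydroxy-4-oxo-4H-chromen-7-yl sulfate | O=c1cc(-c2ccc(OCc3ccccc3)c(OCc3ccccc3)c2)oc2cc(OS(=O)(=O)[O-])c(O)c(OCc3ccccc3)c12.CC[NH+](CC)CC | intermediate
13 | 6-hydroxyluteolin 7-sulfate, 2-(3,4-dihydroxyphenyl)-5,6-dihydroxy-4-oxo-4H-chromen-7-yl hydrogen sulfate | O=c1cc(-c2ccc(O)c(O)c2)oc2cc(OS(=O)(=O)O)c(O)c(O)c12 | target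

Total step count: 7
Longest linear sequence: 7 steps (1 to 13)

**Steps most likely to fail**

Step 5 (anodic ring closure). The enol oxygen may attack ipso at the benzyloxy-bearing carbon with loss of benzyl alcohol. Quinone and diketone may couple between molecules. The product catechol may be oxidised further. The fallback closes ring C through an oxygen already present on ring A, by the classical dehydrative flavone synthesis; it sets out from 6 and comes back to the route at 13.
- Ester 6 would be condensed (LiN(SiMe3)2, THF) with commercial 1-(6-hydroxy-2,3,4-trimethoxyphenyl)ethanone to give 1-[3,4-bis(benzyloxy)phenyl]-3-(6-hydroxy-2,3,4-trimethoxyphenyl)propane-1,3-dione F1.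
- Hot 48% HBr in acetic acid would cyclodehydrate F1 and cleave all five ethers to 6-hydroxyluteolin F2.
- Ac2O in pyridine would give 6-hydroxyluteolin pentaacetate F3.
- Thiophenol and imidazole in N-methylpyrrolidone at 0 °C would remove only the acetyl group on O7, the ester of the most acidic phenol, to give 2-[3,4-bis(acetyloxy)phenyl]-7-hydroxy-4-oxo-4H-chromene-5,6-diyl diacetate F4.
- SO3·NEt3 in DMF would give triethylammonium 5,6-bis(acetyloxy)-2-[3,4-bis(acetyloxy)phenyl]-4-oxo-4H-chromen-7-yl sulfate F5.
- Methanolysis of the four acetates (K2CO3 cat., MeOH, 0 °C, argon) and the same cold acidic resin would deliver 13.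

Step 6 (sulfation). Sulfation may be unselective between the 6- and 7-hydroxyls or run on to the bis-sulfate, giving anionic mixtures that are hard to separate. The fallback introduces the sulfate in masked, neutral form; it sets out from 10 and comes back to the route at 13.
- 2,2,2-Trichloroethyl chlorosulfate with Et3N and 4-(dimethylamino)pyridine in THF would give 5-(benzyloxy)-2-[3,4-bis(benzyloxy)phenyl]-6-hydroxy-4-oxo-4H-chromen-7-yl 2,2,2-trichloroethyl sulfate F6. This neutral diester can be chromatographed free of its 6-isomer and assigned by an NOE to H8.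
- Pd/C with HCO2NH4 in methanol would then remove the trichloroethyl group and the three benzyl ethers in one operation, and the acidic resin would give 13.

Step 3 (Claisen condensation). The electron-rich benzoate is a poor acylating agent, so conversion may stall while the ketone enolate self-condenses. The fallback makes the C2–C3 bond by aldol addition and adjusts the oxidation level afterwards; it sets out from 5 and comes back to the route at 7.
- The lithium enolate of 5 (LiN(iPr)2, THF, −78 °C) would add to commercial 3,4-bis(benzyloxy)benzaldehyde to give racemic 1-[4-(benzyloxy)-2,2-diphenyl-1,3-benzodioxol-5-yl]-3-[3,4-bis(benzyloxy)phenyl]-3-hydroxypropan-1-one F7.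
- Dess–Martin periodinane in CH2Cl2 would oxidise F7 to the diketone 7.

**Further compounds**

F1 | step 5 | 1-[3,4-bis(benzyloxy)phenyl]-3-(6-hydroxy-2,3,4-trimethoxyphenyl)propane-1,3-dione | COc1cc(O)c(C(=O)CC(=O)c2ccc(OCc3ccccc3)c(OCc3ccccc3)c2)c(OC)c1OC
F2 | step 5 | 6-hydroxyluteolin, 2-(3,4-dihydroxyphenyl)-5,6,7-trihydroxy-4H-chromen-4-one | O=c1cc(-c2ccc(O)c(O)c2)oc2cc(O)c(O)c(O)c12
F3 | step 5 | 6-hydroxyluteolin pentaacetate, 2-[3,4-bis(acetyloxy)phenyl]-4-oxo-4H-chromene-5,6,7-triyl triacetate | CC(=O)Oc1ccc(-c2cc(=O)c3c(OC(C)=O)c(OC(C)=O)c(OC(C)=O)cc3o2)cc1OC(C)=O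
F4 | step 5 | 2-[3,4-bis(acetyloxy)phenyl]-7-hydroxy-4-oxo-4H-chromene-5,6-diyl diacetate | CC(=O)Oc1ccc(-c2cc(=O)c3c(OC(C)=O)c(OC(C)=O)c(O)cc3o2)cc1OC(C)=O
F5 | step 5 | triethylammonium 5,6-bis(acetyloxy)-2-[3,4-bis(acetyloxy)phenyl]-4-oxo-4H-chromen-7-yl sulfate | CC(=O)Oc1ccc(-c2cc(=O)c3c(OC(C)=O)c(OC(C)=O)c(OS(=O)(=O)[O-])cc3o2)cc1OC(C)=O.CC[NH+](CC)CC
F6 | step 6 | 5-(benzyloxy)-2-[3,4-bis(benzyloxy)phenyl]-6-hydroxy-4-oxo-4H-chromen-7-yl 2,2,2-trichloroethyl sulfate | O=c1cc(-c2ccc(OCc3ccccc3)c(OCc3ccccc3)c2)oc2cc(OS(=O)(=O)OCC(Cl)(Cl)Cl)c(O)c(OCc3ccccc3)c12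
F7 | step 3 | 1-[4-(benzyloxy)-2,2-diphenyl-1,3-benzodioxol-5-yl]-3-[3,4-bis(benzyloxy)phenyl]-3-hydroxypropan-1-one (racemic) | O=C(CC(O)c1ccc(OCc2ccccc2)c(OCc2ccccc2)c1)c1ccc2OC(c3ccccc3)(c3ccccc3)Oc2c1OCc1ccccc1
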